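**Plan**

- Cuts: the S–O bond of the 3'-sulfate and the four benzyl–O bonds are removed first; ring B is then cut at C1'–C6' and C2'–C3', leaving a 2-ethynylchromone (rings A and C) and a 3,4-dioxygenated furan.
- Enabling feature: ring B carries oxygen on the three adjacent carbons C3', C4' and C5' between the CH groups C2' and C6', and only O3' must differ from its neighbours. A 3,4-bis(benzyloxy)furan supplies C3'–C6' with O4' and O5' already capped, and its ring oxygen becomes the one free hydroxyl, O3'.
- Forward order: ring C is closed onto ring A (phloroglucinol ketone plus oxalate) and its C2 ester is converted to an ethynyl group. The furan is built separately from diglycolate and oxalate. Ring B is formed last by Diels–Alder addition and opening of the oxygen bridge.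
- End game: sulfation of the single phenol, then hydrogenolysis of all benzyl ethers.
- Stereochemistry: the target has no stereocentre; the two bridgehead centres of the cycloadduct are transient and disappear on aromatisation.

Key step: step 10

Remark on the chemistry: the sulfate monoesters 16 and 17 are written as hydrogen sulfates, the form in which the target is drawn; each would be handled as its pyridinium salt and the acid form of 17 set free on a cation-exchange resin (acid form) only at the end.

**Route**

Step 1
Reactants: 1 2',4',6'-trihydroxyacetophenone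
Product: 2 1-[2,4-bis(benzyloxy)-6-hydroxyphenyl]ethan-1-one
Conditions: BnBr (2.1 equiv), K2CO3, DMF, rt
Reagents that add atoms: benzyl bromide, BrCc1ccccc1
Why: Williamson etherification in which the hydroxyl hydrogen-bonded to the acetyl oxygen is the least nucleophilic and should stay free when two equivalents of benzyl bromide are used.

Step 2
Reactants: 2 1-[2,4-bis(benzyloxy)-6-hydroxyphenyl]ethan-1-one; 3 diethyl oxalate
Product: 5 ethyl 5,7-bis(benzyloxy)-4-oxo-4H-chromene-2-carboxylate, via diketo ester 4 (not isolated)
Conditions: NaOEt, EtOH, reflux; then HCl (cat.), EtOH, 70 °C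
Reagents that add atoms: none
Why: Crossed Claisen condensation of the methyl ketone enolate with the non-enolisable oxalate gives the diketo ester, and acid then closes ring C by addition of the free phenol to the 2-keto group and loss of water, the standard entry to chromone-2-carboxylates.

Step 3
Reactants: 5 ethyl 5,7-bis(benzyloxy)-4-oxo-4H-chromene-2-carboxylate
Product: 6 5,7-bis(benzyloxy)-2-(hydroxymethyl)-4H-chromen-4-one
Conditions: NaBH4, MeOH/THF, 0 °C
Reagents that add atoms: none
Why: Chemoselective borohydride reduction, because the ester on the electron-poor C2 is activated whereas the C4 carbonyl is a vinylogous ester and should be inert at low temperature.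

Step 4
Reactants: 6 5,7-bis(benzyloxy)-2-(hydroxymethyl)-4H-chromen-4-one
Product: 7 5,7-bis(benzyloxy)-4-oxo-4H-chromene-2-carbaldehyde
Conditions: Dess–Martin periodinane, CH2Cl2, rt
Reagents that add atoms: none
Why: Dess–Martin oxidation of the primary allylic-type alcohol stops at the aldehyde under neutral, non-nucleophilic conditions that spare the pyranone and the benzyl ethers.

Step 5
Reactants: 7 5,7-bis(benzyloxy)-4-oxo-4H-chromene-2-carbaldehyde
Product: 8 5,7-bis(benzyloxy)-2-ethynyl-4H-chromen-4-one
Conditions: dimethyl (1-diazo-2-oxopropyl)phosphonate, K2CO3, MeOH/THF, 0 °C to rt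
Reagents that add atoms: dimethyl (1-diazo-2-oxopropyl)phosphonate, CC(=O)C(=[N+]=[N-])P(=O)(OC)OC
Why: Ohira–Bestmann (Seyferth–Gilbert) homologation, in which the diazomethylphosphonate anion adds to the aldehyde, Horner–Wadsworth–Emmons-type elimination gives a diazoalkene, and loss of N2 with a 1,2-hydrogen shift delivers the terminal alkyne without strong base.

Step 6
Reactants: 9 diethyl diglycolate (diethyl 2,2'-oxydiacetate); 3 diethyl oxalate
Product: 10 diethyl 3,4-dihydroxyfuran-2,5-dicarboxylate
Conditions: NaOEt, EtOH, reflux; then aq. HCl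
Reagents that add atoms: none
Why: Double Claisen (Hinsberg-type) condensation of the two α-methylene groups of the diglycolate with the oxalate closes the five-membered ring, whose dione tautomerises to the aromatic 3,4-dihydroxyfuran.

Step 7
Reactants: 10 diethyl 3,4-dihydroxyfuran-2,5-dicarboxylate
Product: 11 diethyl 3,4-bis(benzyloxy)furan-2,5-dicarboxylate
Conditions: BnBr (2.2 equiv), K2CO3, DMF, 80 °C
Reagents that add atoms: benzyl bromide, BrCc1ccccc1
Why: Williamson O-benzylation of the two acidic enolic hydroxyls, the only nucleophilic sites of the diester.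

Step 8
Reactants: 11 diethyl 3,4-bis(benzyloxy)furan-2,5-dicarboxylate
Product: 12 3,4-bis(benzyloxy)furan-2,5-dicarboxylic acid
Conditions: NaOH, EtOH/H2O, reflux; then aq. HCl
Reagents that add atoms: sodium hydroxide, [Na+].[OH-]
Why: Saponification of both ethyl esters followed by acidification, with the benzyl ethers inert to hydroxide.

Step 9
Reactants: 12 3,4-bis(benzyloxy)furan-2,5-dicarboxylic acid
Product: 13 3,4-bis(benzyloxy)furan
Conditions: Cu powder, quinoline, 190 °C
Reagents that add atoms: none
Why: Copper-mediated thermal protodecarboxylation of a furan-2-carboxylic acid, the usual way to free the α-positions of 3,4-dialkoxyfurans, with the electron-rich furan to be used promptly.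

Step 10
Reactants: 8 5,7-bis(benzyloxy)-2-ethynyl-4H-chromen-4-one; 13 3,4-bis(benzyloxy)furan
Product: 15 5,7-bis(benzyloxy)-2-[3,4-bis(benzyloxy)-5-hydroxyphenyl]-4H-chromen-4-one, via oxanorbornadiene 14 (not isolated)
Conditions: 13 (2 equiv), ZnI2 (1 equiv), CH2Cl2, rt to 40 °C
Reagents that add atoms: none
Why: The symmetric furan 13, made electron-rich by its two enol-ether oxygens, adds through C2 and C5 across the terminal alkyne of 8 in a normal-demand (4+2) cycloaddition, the alkyne being the vinylogue of an ynone through C2=C3–C4=O and further polarised when ZnI2 binds the basic pyranone carbonyl and lends C2 benzopyrylium character. The closest known reaction type is the Diels–Alder addition of furans, 3,4-dialkoxyfurans included, to propiolates and ynones followed by acid or Lewis-acid isomerisation of the 7-oxanorbornadiene to a phenol. Ring B closes intermolecularly as a six-membered carbocycle by the cycloaddition itself, which forms C1'–C6' and C2'–C3' in one suprafacial event, and the oxygen bridge of adduct 14 is then cleaved by ZnI2. No stereocentre has to be controlled, since the two bridgehead centres of racemic 14 are lost on aromatisation and the symmetry of the furan makes the orientation of the addition irrelevant. The step needs the bridge to open at C6', the bridgehead beside the chromonyl-bearing C1': that ionisation spreads the charge over C6', C2' and the benzyloxy-bearing C4', whereas ionisation at C3' would place charge on C1' next to the electron-poor chromone C2, so loss of the C3' proton should leave the hydroxyl at C3', meta to C1', as with acceptor-substituted 7-oxanorbornadienes, which open to meta-hydroxy arenes. Selectivity for the alkyne over C2=C3 rests on the ring oxygen and the extra substituent on that double bond, and irreversible aromatisation should remove 14 before a second furan adds or cycloreversion sets in.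

Step 11
Reactants: 15 5,7-bis(benzyloxy)-2-[3,4-bis(benzyloxy)-5-hydroxyphenyl]-4H-chromen-4-one
Product: 16 5-[5,7-bis(benzyloxy)-4-oxo-4H-chromen-2-yl]-2,3-bis(benzyloxy)phenyl hydrogen sulfate
Conditions: SO3·pyridine, pyridine, 50 °C
Reagents that add atoms: sulfur trioxide–pyridine complex, [O-]S(=O)(=O)[n+]1ccccc1
Why: O-sulfation of a phenol with the SO3·pyridine complex, the site being fixed because 15 has a single hydroxyl.

Step 12
Reactants: 16 5-[5,7-bis(benzyloxy)-4-oxo-4H-chromen-2-yl]-2,3-bis(benzyloxy)phenyl hydrogen sulfate
Product: 17 tricetin 3'-sulfate, 5-(5,7-dihydroxy-4-oxo-4H-chromen-2-yl)-2,3-dihydroxyphenyl hydrogen sulfate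
Conditions: H2 (1 atm), 10% Pd/C, THF/MeOH, rt
Reagents that add atoms: none
Why: Catalytic hydrogenolysis of the four aryl benzyl ethers at ambient pressure, conditions under which an aryl sulfate held as its salt and the flavone C2–C3 double bond should persist if the reaction is stopped at the calculated hydrogen uptake.

**Compound list**

1 | 2',4',6'-trihydroxyacetophenone | CC(=O)c1c(O)cc(O)cc1O | starting material
2 | 1-[2,4-bis(benzyloxy)-6-hydroxyphenyl]ethan-1-one | CC(=O)c1c(O)cc(OCc2ccccc2)cc1OCc1ccccc1 | intermediate
3 | diethyl oxalate | CCOC(=O)C(=O)OCC | starting material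
4 | ethyl 4-[2,4-bis(benzyloxy)-6-hydroxyphenyl]-2,4-dioxobutanoate (diketo ester, not isolated) | CCOC(=O)C(=O)CC(=O)c1c(O)cc(OCc2ccccc2)cc1OCc1ccccc1 | intermediate
5 | ethyl 5,7-bis(benzyloxy)-4-oxo-4H-chromene-2-carboxylate | CCOC(=O)c1cc(=O)c2c(OCc3ccccc3)cc(OCc3ccccc3)cc2o1 | intermediate
6 | 5,7-bis(benzyloxy)-2-(hydroxymethyl)-4H-chromen-4-one | OCc1cc(=O)c2c(OCc3ccccc3)cc(OCc3ccccc3)cc2o1 | intermediate
7 | 5,7-bis(benzyloxy)-4-oxo-4H-chromene-2-carbaldehyde | O=Cc1cc(=O)c2c(OCc3ccccc3)cc(OCc3ccccc3)cc2o1 | intermediate
8 | 5,7-bis(benzyloxy)-2-ethynyl-4H-chromen-4-one | C#Cc1cc(=O)c2c(OCc3ccccc3)cc(OCc3ccccc3)cc2o1 | intermediate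
9 | diethyl diglycolate (diethyl 2,2'-oxydiacetate) | CCOC(=O)COCC(=O)OCC | starting material
10 | diethyl 3,4-dihydroxyfuran-2,5-dicarboxylate | CCOC(=O)c1oc(C(=O)OCC)c(O)c1O | intermediate
11 | diethyl 3,4-bis(benzyloxy)furan-2,5-dicarboxylate | CCOC(=O)c1oc(C(=O)OCC)c(OCc2ccccc2)c1OCc1ccccc1 | intermediate
12 | 3,4-bis(benzyloxy)furan-2,5-dicarboxylic acid | OC(=O)c1oc(C(=O)O)c(OCc2ccccc2)c1OCc1ccccc1 | intermediate
13 | 3,4-bis(benzyloxy)furan | c1occ(OCc2ccccc2)c1OCc1ccccc1 | intermediate
14 | 5,7-bis(benzyloxy)-2-[5,6-bis(benzyloxy)-7-oxabicyclo[2.2.1]hepta-2,5-dien-2-yl]-4H-chromen-4-one (racemic, one enantiomer drawn; not isolated) | O=c1cc(C2=C[C@@H]3O[C@H]2C(OCc2ccccc2)=C3OCc2ccccc2)oc2cc(OCc3ccccc3)cc(OCc3ccccc3)c12 | intermediate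
15 | 5,7-bis(benzyloxy)-2-[3,4-bis(benzyloxy)-5-hydroxyphenyl]-4H-chromen-4-one | O=c1cc(-c2cc(O)c(OCc3ccccc3)c(OCc3ccccc3)c2)oc2cc(OCc3ccccc3)cc(OCc3ccccc3)c12 | intermediate
16 | 5-[5,7-bis(benzyloxy)-4-oxo-4H-chromen-2-yl]-2,3-bis(benzyloxy)phenyl hydrogen sulfate | O=c1cc(-c2cc(OS(=O)(=O)O)c(OCc3ccccc3)c(OCc3ccccc3)c2)oc2cc(OCc3ccccc3)cc(OCc3ccccc3)c12 | intermediate
17 | tricetin 3'-sulfate | O=c1cc(-c2cc(O)c(O)c(OS(=O)(=O)O)c2)oc2cc(O)cc(O)c12 | target

**Count**

Total steps: 12. Longest linear sequence: 8 steps (steps 1–5, then 10–12); the furan branch (steps 6–9) joins at step 10.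

**Steps most likely to fail**

Step 10. The cycloaddition may stall because the alkyne is activated only through the pyranone. The Lewis acid may instead consume the furan by decomposition or by conjugate addition at the alkyne terminus without ring closure. The bridge could also open in the wrong sense, or the 5-benzyl ether could be lost at the chelating carbonyl. The fallback keeps the furan as the source of ring B but uses a directly activated alkyne and closes ring C afterwards; it sets out from 13 and 2. Furan 13 and methyl propiolate (ZnI2, CH2Cl2) should give, by the established furan–propiolate cycloaddition and aromatisation, methyl 3,4-bis(benzyloxy)-5-hydroxybenzoate F1. Its phenol is capped with MOMCl and i-Pr2NEt to give methyl 3,4-bis(benzyloxy)-5-(methoxymethoxy)benzoate F2. Claisen condensation of F2 with the lithium dianion of ketone 2 (LiN(SiMe3)2, THF, −78 °C to rt) gives 1-[2,4-bis(benzyloxy)-6-hydroxyphenyl]-3-[3,4-bis(benzyloxy)-5-(methoxymethoxy)phenyl]propane-1,3-dione F3. HCl in MeOH/THF then cyclodehydrates the diketone to the flavone and removes the methoxymethyl group, which returns to the route at 15.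

Step 5. The polarisation that makes the alkyne a dienophile also exposes it to conjugate addition of methoxide, and the pyranone may be opened by attack at C2 in basic methanol. The fallback avoids alkoxide and sets out from 7. Olefination with CBr4 and PPh3 (first stage of the Corey–Fuchs sequence) gives 5,7-bis(benzyloxy)-2-(2,2-dibromoethenyl)-4H-chromen-4-one F4. Pd(PPh3)4-catalysed hydrogenolysis with Bu3SnH removes the bromine trans to the ring and gives 5,7-bis(benzyloxy)-2-[(Z)-2-bromoethenyl]-4H-chromen-4-one F5. Anti elimination of HBr with Bu4NF in DMF then returns to the route at 8.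

Step 12. The sulfate ester may be lost by acid-catalysed solvolysis while the salt is hydrogenated and concentrated, debenzylation may be slow on a catalyst inhibited by the ionic substrate, or the C2–C3 double bond may be saturated on prolonged exposure. The fallback carries the sulfate as a neutral diester and sets out from 15. Sulfation with 2,2,2-trichloroethyl chlorosulfate (Et3N, DMAP, THF) gives 5-[5,7-bis(benzyloxy)-4-oxo-4H-chromen-2-yl]-2,3-bis(benzyloxy)phenyl 2,2,2-trichloroethyl sulfate F6, which can be purified on silica. Transfer hydrogenolysis (10% Pd/C, HCO2NH4, MeOH/THF) then removes the trichloroethyl group reductively and the four benzyl ethers in one buffered operation. The sulfate appears only at the end, as its ammonium salt, and this returns to the route at 17.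

**Further compounds**

F1 | step 10 | methyl 3,4-bis(benzyloxy)-5-hydroxybenzoate | COC(=O)c1cc(O)c(OCc2ccccc2)c(OCc2ccccc2)c1
F2 | step 10 | methyl 3,4-bis(benzyloxy)-5-(methoxymethoxy)benzoate | COCOc1cc(C(=O)OC)cc(OCc2ccccc2)c1OCc1ccccc1
F3 | step 10 | 1-[2,4-bis(benzyloxy)-6-hydroxyphenyl]-3-[3,4-bis(benzyloxy)-5-(methoxymethoxy)phenyl]propane-1,3-dione | COCOc1cc(C(=O)CC(=O)c2c(O)cc(OCc3ccccc3)cc2OCc2ccccc2)cc(OCc2ccccc2)c1OCc1ccccc1
F4 | step 5 | 5,7-bis(benzyloxy)-2-(2,2-dibromoethenyl)-4H-chromen-4-one | BrC(Br)=Cc1cc(=O)c2c(OCc3ccccc3)cc(OCc3ccccc3)cc2o1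
F5 | step 5 | 5,7-bis(benzyloxy)-2-[(Z)-2-bromoethenyl]-4H-chromen-4-one | Br/C=C\c1cc(=O)c2c(OCc3ccccc3)cc(OCc3ccccc3)cc2o1
F6 | step 12 | 5-[5,7-bis(benzyloxy)-4-oxo-4H-chromen-2-yl]-2,3-bis(benzyloxy)phenyl 2,2,2-trichloroethyl sulfate | O=c1cc(-c2cc(OS(=O)(=O)OCC(Cl)(Cl)Cl)c(OCc3ccccc3)c(OCc3ccccc3)c2)oc2cc(OCc3ccccc3)cc(OCc3ccccc3)c12
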